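Readings and results were generated by integration on assumed constants; scatter was added.

- The day is my unit: I want to know what a day of standing does to L once G has stopped growing.

| flask | J | X | remark | time |
|---|---|---|---|---|
| Thursday's | 0.050 M | 0.060 M | run made earlier |  |
| Saturday's | 0.050 M | 0.084 M | run made earlier |  |
| Sunday's | 0.050 M | 0.13 M | run made earlier |  |
| oak | 0.050 M | 0.0600 M (fed, over 2.5 d) | all else is in the flask from the start; the feed brings no volume worth counting | 4.0 d |
| cedar | 0.050 M (fed, over 2.5 d) | 0.0600 M | all else is in the flask from the start; the feed brings no volume worth counting | 4.0 d |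
| alder | 0.050 M | 0.0600 M | everything together at the start | 4.0 d |

- Thursday's (time / d: L / %, G / %): 0.500: 40.8, 18.0; 1.04: 32.6, 20.5; 1.25: 29.5, 21.3; 2.08: 18.1, 18.6; 2.50: 15.6, 22.2
- Saturday's (time / d: L / %, G / %): 1.04: 31.7, 33.2; 2.08: 20.5, 34.1; 3.00: 10.0, 34.4; 4.00: 8.0, 35.3; 5.00: 6.9, 34.8
- Sunday's (time / d: L / %, G / %): 1.04: 24.4, 52.9; 2.08: 12.6, 55.6; 3.00: 7.6, 55.1; 4.00: 5.4, 55.1; 5.00: 2.4, 56.7

(standard deviation of a reading: 1 percentage point)



- the flask with the highest share of L in L plus G ("all alike" if they lie within 1.5 percentage points) (oak / cedar / alder / all alike)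
- share of L in L plus G at the end, oak
- share of L in L plus G at the end, cedar
- share of L in L plus G at the end, alder

- Saturday's run shows it. From 2.08 d to 5.00 d, G stays level, 34.1% and then 34.8%, but L falls from 20.5% to 6.9%. I read this as a first-order leak of L, with a reading of 1.86 d: this is the leak half-life h, the half-life of L while G stands still.
- Alder is Thursday's run carried on, so I build it up from there. I start with the two additions, J to L and L to G, and assume that they have stopped by the last reading at 2.50 d, so the share L/(L+G) is that of this reading, 41.3%.
- Now I add the leak as a correction. Over the remaining 1.50 d, h takes L down to 8.92%, and the share drops to 28.7%, which is 13 percentage points lower.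
- The single G reading carries scatter too. Thursday's last three G readings average 20.7%, and with that G my figure for alder is 30.1%.
- I set no figure for oak or cedar: I hold no reading of when G stops growing under a feed, and h as I read it holds from that moment.
- The forecast puts oak highest, at 52% (44% to 60%), and says of this flask that “L forms late”. It gives cedar 33% (22% to 46%) and alder 26% (22% to 31%); its alder lies below my 30.1%.
- The flasks give 28.9% for oak, 39.4% for cedar and 29.4% for alder, so cedar stands highest. Alder lies near my 30.1%, and the forecast for oak stands 23 points above the flask.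

    2 X → E (k = 1.17 M⁻¹ h⁻¹)
    J + D → Q (k = 0.388 M⁻¹ h⁻¹)
    J + X → L + D (k = 5.47 M⁻¹ h⁻¹)
    X + L → G + D (k = 2.77 M⁻¹ h⁻¹)
    L → Z (k = 0.0183 h⁻¹)

- Oak and cedar part at the end of the feed, 2.50 d. In oak, X still stands at 15.2% of its charge and X + L → G + D runs on, with G rising from 21.7% to 28.8% while L drops from 25.2% to 11.7%. In cedar, X, the limiting reagent, is down to 0.131%, G goes from 8.89% to 8.90%, and L → Z carries on, with L at 11.0% of the J charged. Over the last 1.50 d, h brings that L to 6.30%, and cedar holds 5.78%.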